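The route rests on cutting the bond between the hydroxymethyl-bearing alkene carbon of the dienyl chain and the adjacent CH2 of the two-carbon tether to the decalin (rings A and B). The key step exploits the primary allylic hydroxyl on that alkene carbon: its magnesium alkoxide directs a CuI-catalysed anti-carbomagnesiation of 5-(trimethylsilyl)penta-2,4-diyn-1-ol by the sclareolide-derived homoallylic Grignard reagent, forging this bond and the E trisubstituted alkene in one operation through a five-membered oxamagnesacycle. The precursor is thus a linear diynol with no alkene and no furanone; the butenolide ring (ring C) is closed last by Sonogashira coupling and 5-exo lactonisation with (Z)-3-iodobut-2-enoic acid.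

Key step: step 5

Remark: natural (+)-sclareolide is assumed to supply the (4aS,8aS) ring fusion of the target; its two other stereocentres are removed when the tetrasubstituted alkene is formed.

Step 1
Reactants: 1 (+)-sclareolide
Product: 2 methyl 2-[(4aS,8aS)-2,5,5,8a-tetramethyl-3,4,4a,5,6,7,8,8a-octahydronaphthalen-1-yl]acetate
Conditions: conc. H2SO4, MeOH, reflux (equilibrating); chromatography on AgNO3-impregnated silica
Reagents that add atoms: methanol, CO
Why: Acid-mediated alkyl–oxygen cleavage of the tertiary lactone gives the ring B tertiary cation, which should lose the ring proton next to the side chain to give the thermodynamically favoured tetrasubstituted C1=C2 alkene (E1 elimination) while the acid is trapped by Fischer esterification, leaving the two ring-fusion stereocentres untouched.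

Step 2
Reactants: 2 methyl 2-[(4aS,8aS)-2,5,5,8a-tetramethyl-3,4,4a,5,6,7,8,8a-octahydronaphthalen-1-yl]acetate
Product: 3 2-[(4aS,8aS)-2,5,5,8a-tetramethyl-3,4,4a,5,6,7,8,8a-octahydronaphthalen-1-yl]ethan-1-ol
Conditions: LiAlH4, Et2O, 0 °C → rt; H2O, aq NaOH work-up
Reagents that add atoms: none
Why: LiAlH4 reduction of the ester to the primary alcohol should proceed cleanly because the isolated tetrasubstituted alkene is inert to hydride.

Step 3
Reactants: 3 2-[(4aS,8aS)-2,5,5,8a-tetramethyl-3,4,4a,5,6,7,8,8a-octahydronaphthalen-1-yl]ethan-1-ol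
Product: 4 (4aS,8aS)-1-(2-bromoethyl)-2,5,5,8a-tetramethyl-3,4,4a,5,6,7,8,8a-octahydronaphthalene
Conditions: CBr4, PPh3, CH2Cl2, 0 °C
Reagents that add atoms: carbon tetrabromide, BrC(Br)(Br)Br
Why: Appel reaction, in which bromide displaces the alkoxyphosphonium group by SN2 at the primary carbon under neutral conditions that should not touch the hindered alkene.

Step 4
Reactants: 5 1,4-bis(trimethylsilyl)buta-1,3-diyne
Product: 7 5-(trimethylsilyl)penta-2,4-diyn-1-ol, via lithium 4-(trimethylsilyl)buta-1,3-diyn-1-ide 6 (not isolated)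
Conditions: MeLi·LiBr (1.0 equiv), Et2O, rt; then (CH2O)n, THF, −78 °C → rt; aq NH4Cl
Reagents that add atoms: paraformaldehyde (as formaldehyde), C=O
Why: Methyllithium should cleave one alkynyl–silicon bond selectively (monodesilylation), and the resulting lithium acetylide adds to formaldehyde (acetylide 1,2-addition) to give the propargylic alcohol.

Step 5
Reactants: 4 (4aS,8aS)-1-(2-bromoethyl)-2,5,5,8a-tetramethyl-3,4,4a,5,6,7,8,8a-octahydronaphthalene; 7 5-(trimethylsilyl)penta-2,4-diyn-1-ol
Product: 12 (2E)-2-{2-[(4aS,8aS)-2,5,5,8a-tetramethyl-3,4,4a,5,6,7,8,8a-octahydronaphthalen-1-yl]ethyl}pent-2-en-4-yn-1-ol, via homoallylic Grignard reagent 8 (not isolated), via bromomagnesium alkoxide of the diynol 9 (not isolated), via oxamagnesacycle chelate 10 (not isolated), via silyl enynol 11 (not isolated)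
Conditions: 4, Mg (I2-activated), THF, 40 °C; separately 7, MeMgBr (1.0 equiv), THF, −20 °C; combine (1.5 equiv of 8), CuI (10 mol %), −20 °C → rt; then MeOH, K2CO3, rt; aq NH4Cl work-up
Reagents that add atoms: none
Why: The organocopper species formed from Grignard reagent 8 and catalytic CuI should deliver the alkyl group to C2 of alkoxide 9 (the alkyne carbon next to the CH2O group) while the alkoxide-bound magnesium closes onto C3 from the opposite face, giving oxamagnesacycle 10 by net anti addition. The closest known reaction type is the CuI-catalysed, alkoxide-directed anti-carbomagnesiation of 2-alkyn-1-ols, and the alkoxide-directed trans-hydroalumination of 2,4-diyn-1-ols shows that a conjugated diyne accepts the same chelate control. No ring of the target is closed; the only ring formed is the transient 2,5-dihydro-1,2-oxamagnesole, which methanol opens by protonolysis with retention at C3. No stereocentre is created, but the E geometry of the trisubstituted alkene (alkynyl trans to CH2OH and cis to the new alkyl chain) follows from the anti addition enforced by the chelate. The step needs regioselectivity for C2 over C3 and over the distal alkyne, which the five-membered chelate (attack at C3 would need a four-membered one) and the SiMe3 cap on C5 should secure; methanolic K2CO3 then removes the silyl group in the same flask.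

Step 6
Reactants: 13 but-2-ynoic acid
Product: 14 (2Z)-3-iodobut-2-enoic acid
Conditions: 57 % aq HI, 80 °C
Reagents that add atoms: hydrogen iodide, I
Why: Conjugate anti-hydroiodination of the ynoic acid (iodide adds at C3, proton at C2 from the opposite side) should give the Z acid with iodine cis to CO2H, as needed for the later lactonisation.

Step 7
Reactants: 12 (2E)-2-{2-[(4aS,8aS)-2,5,5,8a-tetramethyl-3,4,4a,5,6,7,8,8a-octahydronaphthalen-1-yl]ethyl}pent-2-en-4-yn-1-ol; 14 (2Z)-3-iodobut-2-enoic acid
Product: 16 (5Z)-5-{(2E)-3-(hydroxymethyl)-5-[(4aS,8aS)-2,5,5,8a-tetramethyl-3,4,4a,5,6,7,8,8a-octahydronaphthalen-1-yl]pent-2-en-1-ylidene}-4-methylfuran-2(5H)-one, via (2Z,6E)-dienynoic acid 15 (not isolated)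
Conditions: Pd(PPh3)4 (5 mol %), CuI (10 mol %), Et3N, MeCN, rt, argon, dark
Reagents that add atoms: none
Why: Sonogashira coupling (zerovalent palladium, CuI co-catalyst) should give enynoic acid 15, whose carboxylate then adds anti across the metal-activated alkyne in a 5-exo-dig lactonisation followed by protodemetalation, placing the ring oxygen cis to the side chain (Z exocyclic alkene) while the E alkene and the free primary alcohol of 12 are not involved.

Compound list
1 | (+)-sclareolide, (3aR,5aS,9aS,9bR)-3a,6,6,9a-tetramethyldecahydronaphtho[2,1-b]furan-2(1H)-one | CC1(C)CCC[C@]2(C)[C@H]3CC(=O)O[C@]3(C)CC[C@@H]12 | starting material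
2 | methyl 2-[(4aS,8aS)-2,5,5,8a-tetramethyl-3,4,4a,5,6,7,8,8a-octahydronaphthalen-1-yl]acetate | COC(=O)CC1=C(C)CC[C@H]2C(C)(C)CCC[C@]12C | intermediate
3 | 2-[(4aS,8aS)-2,5,5,8a-tetramethyl-3,4,4a,5,6,7,8,8a-octahydronaphthalen-1-yl]ethan-1-ol | OCCC1=C(C)CC[C@H]2C(C)(C)CCC[C@]12C | intermediate
4 | (4aS,8aS)-1-(2-bromoethyl)-2,5,5,8a-tetramethyl-3,4,4a,5,6,7,8,8a-octahydronaphthalene | BrCCC1=C(C)CC[C@H]2C(C)(C)CCC[C@]12C | intermediate
5 | 1,4-bis(trimethylsilyl)buta-1,3-diyne | C[Si](C)(C)C#CC#C[Si](C)(C)C | starting material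
6 | lithium 4-(trimethylsilyl)buta-1,3-diyn-1-ide | [Li]C#CC#C[Si](C)(C)C | intermediate
7 | 5-(trimethylsilyl)penta-2,4-diyn-1-ol | C[Si](C)(C)C#CC#CCO | intermediate
8 | {2-[(4aS,8aS)-2,5,5,8a-tetramethyl-3,4,4a,5,6,7,8,8a-octahydronaphthalen-1-yl]ethyl}magnesium bromide | Br[Mg]CCC1=C(C)CC[C@H]2C(C)(C)CCC[C@]12C | intermediate
9 | bromomagnesium 5-(trimethylsilyl)penta-2,4-diyn-1-olate | C[Si](C)(C)C#CC#CCO[Mg]Br | intermediate
10 | 4-{2-[(4aS,8aS)-2,5,5,8a-tetramethyl-3,4,4a,5,6,7,8,8a-octahydronaphthalen-1-yl]ethyl}-3-[(trimethylsilyl)ethynyl]-2,5-dihydro-1,2-oxamagnesole (solvated chelate, drawn as monomer) | C[Si](C)(C)C#CC1=C(CCC2=C(C)CC[C@H]3C(C)(C)CCC[C@]23C)CO[Mg]1 | intermediate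
11 | (2E)-2-{2-[(4aS,8aS)-2,5,5,8a-tetramethyl-3,4,4a,5,6,7,8,8a-octahydronaphthalen-1-yl]ethyl}-5-(trimethylsilyl)pent-2-en-4-yn-1-ol | C[Si](C)(C)C#C/C=C(/CO)CCC1=C(C)CC[C@H]2C(C)(C)CCC[C@]12C | intermediate
12 | (2E)-2-{2-[(4aS,8aS)-2,5,5,8a-tetramethyl-3,4,4a,5,6,7,8,8a-octahydronaphthalen-1-yl]ethyl}pent-2-en-4-yn-1-ol | C#C/C=C(/CO)CCC1=C(C)CC[C@H]2C(C)(C)CCC[C@]12C | intermediate
13 | but-2-ynoic acid | CC#CC(=O)O | starting material
14 | (2Z)-3-iodobut-2-enoic acid | C/C(I)=C/C(=O)O | intermediate
15 | (2Z,6E)-7-(hydroxymethyl)-3-methyl-9-[(4aS,8aS)-2,5,5,8a-tetramethyl-3,4,4a,5,6,7,8,8a-octahydronaphthalen-1-yl]nona-2,6-dien-4-ynoic acid | C/C(=C/C(=O)O)C#C/C=C(/CO)CCC1=C(C)CC[C@H]2C(C)(C)CCC[C@]12C | intermediate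
16 | (5Z)-5-{(2E)-3-(hydroxymethyl)-5-[(4aS,8aS)-2,5,5,8a-tetramethyl-3,4,4a,5,6,7,8,8a-octahydronaphthalen-1-yl]pent-2-en-1-ylidene}-4-methylfuran-2(5H)-one | CC1=CC(=O)O/C1=C\C=C(\CO)CCC1=C(C)CC[C@H]2C(C)(C)CCC[C@]12C | target

Total step count: 7
Longest linear sequence: 5 steps (steps 1, 2, 3, 5 and 7)

Steps most likely to fail

Step 5. The risk is loss of regio- and stereocontrol on the conjugated diynol. The alkyl group could be delivered to the distal alkyne. The alkynyl-substituted vinylmagnesium could also shift to a cumulenyl species, which would be protonated to the wrong alkene geometry or to a butatriene. The hindered Grignard reagent may also add sluggishly. The fallback makes the same bond by enolate alkylation and sets out from bromide 4. The sodium salt of triethyl phosphonoacetate (NaH, DMF, NaI cat., 60 °C) would be alkylated by 4 to give ethyl 2-(diethoxyphosphoryl)-4-[(4aS,8aS)-2,5,5,8a-tetramethyl-3,4,4a,5,6,7,8,8a-octahydronaphthalen-1-yl]butanoate F1. Horner–Wadsworth–Emmons olefination of F1 with 3-(trimethylsilyl)propynal (NaH, THF, −78 → 0 °C) should favour ethyl (2E)-2-{2-[(4aS,8aS)-2,5,5,8a-tetramethyl-3,4,4a,5,6,7,8,8a-octahydronaphthalen-1-yl]ethyl}-5-(trimethylsilyl)pent-2-en-4-ynoate F2, with the alkynyl group trans to the ester; any Z isomer would be removed by chromatography. Reduction with i-Bu2AlH (CH2Cl2, −78 °C) comes back to the route at silyl enynol 11, which is desilylated (K2CO3, MeOH) to 12 as in step 5.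

Step 1. The risk is poor positional selectivity in the elimination from the tertiary cation, giving trisubstituted and exocyclic alkene isomers, together with re-closure to the lactone under the equilibrating acid. The fallback sets out from 1 and removes the carboxyl group before the alkene is formed. LiAlH4 reduction would give (1R,2R,4aS,8aS)-1-(2-hydroxyethyl)-2,5,5,8a-tetramethyldecahydronaphthalen-2-ol F3. Selective acetylation of the primary hydroxyl (Ac2O, pyridine, 0 °C) would give 2-[(1R,2R,4aS,8aS)-2-hydroxy-2,5,5,8a-tetramethyldecahydronaphthalen-1-yl]ethyl acetate F4. Dehydration under equilibrating acid conditions (TsOH, benzene, reflux, Dean–Stark) should then give 2-[(4aS,8aS)-2,5,5,8a-tetramethyl-3,4,4a,5,6,7,8,8a-octahydronaphthalen-1-yl]ethyl acetate F5, since the acetate side chain cannot re-close a lactone. Methanolysis (K2CO3, MeOH) comes back to the route at alcohol 3.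

Step 7. The risk is competing 6-endo closure to a 2-pyranone, oxidative homocoupling of the terminal alkyne, and base-induced degradation of the ylidene butenolide during the one-pot process. The fallback separates the coupling from the ring closure and sets out from 12 and 14. Acid 14 would be esterified (MeOH, H2SO4 cat.) to methyl (2Z)-3-iodobut-2-enoate F6. Sonogashira coupling of F6 with 12 (PdCl2(PPh3)2, CuI, Et3N, THF, rt) would give methyl (2Z,6E)-7-(hydroxymethyl)-3-methyl-9-[(4aS,8aS)-2,5,5,8a-tetramethyl-3,4,4a,5,6,7,8,8a-octahydronaphthalen-1-yl]nona-2,6-dien-4-ynoate F7. Saponification (LiOH, THF/H2O, 0 °C) gives acid 15, now isolated. Silver-promoted 5-exo-dig lactonisation (AgNO3 cat., acetone, rt, dark) under neutral conditions then comes back to the route at 16.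

Further compounds
F1 | step 5 | ethyl 2-(diethoxyphosphoryl)-4-[(4aS,8aS)-2,5,5,8a-tetramethyl-3,4,4a,5,6,7,8,8a-octahydronaphthalen-1-yl]butanoate | CCOC(=O)C(CCC1=C(C)CC[C@H]2C(C)(C)CCC[C@]12C)P(=O)(OCC)OCC
F2 | step 5 | ethyl (2E)-2-{2-[(4aS,8aS)-2,5,5,8a-tetramethyl-3,4,4a,5,6,7,8,8a-octahydronaphthalen-1-yl]ethyl}-5-(trimethylsilyl)pent-2-en-4-ynoate | CCOC(=O)/C(CCC1=C(C)CC[C@H]2C(C)(C)CCC[C@]12C)=C/C#C[Si](C)(C)C
F3 | step 1 | (1R,2R,4aS,8aS)-1-(2-hydroxyethyl)-2,5,5,8a-tetramethyldecahydronaphthalen-2-ol | CC1(C)CCC[C@]2(C)[C@@H](CCO)[C@](C)(O)CC[C@@H]12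
F4 | step 1 | 2-[(1R,2R,4aS,8aS)-2-hydroxy-2,5,5,8a-tetramethyldecahydronaphthalen-1-yl]ethyl acetate | CC1(C)CCC[C@]2(C)[C@@H](CCOC(C)=O)[C@](C)(O)CC[C@@H]12
F5 | step 1 | 2-[(4aS,8aS)-2,5,5,8a-tetramethyl-3,4,4a,5,6,7,8,8a-octahydronaphthalen-1-yl]ethyl acetate | CC(=O)OCCC1=C(C)CC[C@H]2C(C)(C)CCC[C@]12C
F6 | step 7 | methyl (2Z)-3-iodobut-2-enoate | C/C(I)=C/C(=O)OC
F7 | step 7 | methyl (2Z,6E)-7-(hydroxymethyl)-3-methyl-9-[(4aS,8aS)-2,5,5,8a-tetramethyl-3,4,4a,5,6,7,8,8a-octahydronaphthalen-1-yl]nona-2,6-dien-4-ynoate | C/C(=C/C(=O)OC)C#C/C=C(/CO)CCC1=C(C)CC[C@H]2C(C)(C)CCC[C@]12C
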